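**Retrosynthetic overview**
- Target ⇐ reagent-controlled epoxidation of a prenyl group on the α-hydroxy methyl ketone ⇐ oxidation of a sec,tert-diol ⇐ a 4,4,5-trisubstituted cyclic carbonate carrying the bromochlorocyclohexane.
- Key disconnection: the ring bond CH2–CH(side chain) of the cyclohexane and the C–O bond of the tertiary carbinol are cut together, leading back to an acyclic (S,S)-bromochloride with a primary alcohol, a Z-trisubstituted alkene and an (S)-allylic tert-butyl carbonate.
- Acyclic bromochloride ⇐ Z,Z-triene allylic alcohol by catalytic enantioselective bromochlorination.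
- Triene ⇐ B-alkyl Suzuki union of a (Z)-vinyl iodide (from (S)-but-3-yn-2-ol by anti-allylmagnesiation/iodination, then cross-metathesis) with a (Z)-dienol from a commercial enynol.
- Ring order: cyclohexane and 1,3-dioxolan-2-one form in one operation; the carbonate ring is then opened and the oxirane is formed last.

Assumption: in step 5 the antipode of the chiral Schiff-base ligand is the one that gives the (7S,8S)-bromochloride from the (Z)-allylic alcohol; both antipodes are accessible.

**Step 1**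
Reactants: 1 (S)-but-3-yn-2-ol; 2 allylmagnesium bromide
Product: 5 tert-butyl [(2S,3Z)-3-(iodomethylidene)hex-5-en-2-yl] carbonate, via oxamagnesacycle 3 (not isolated), via magnesium iodoalkoxide 4 (not isolated)
Conditions: 2 (2.2 equiv), CuI (5 mol%), Et2O, −20 °C → rt; then I2, THF, −40 → 0 °C; then Boc2O, rt
Reagents that add atoms: iodine, II; di-tert-butyl dicarbonate, CC(C)(C)OC(=O)OC(=O)OC(C)(C)C
Why: Copper-catalysed anti-carbomagnesiation of a propargylic alkoxide puts allyl on the internal alkyne carbon and Mg on the terminal carbon inside a five-membered chelate, so iodination with retention places I cis to the carbinol carbon (Z), and the untouched (S)-alkoxide is acylated in the same pot.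

**Step 2**
Reactants: 5 tert-butyl [(2S,3Z)-3-(iodomethylidene)hex-5-en-2-yl] carbonate; 6 2-methylbut-2-ene
Product: 7 tert-butyl [(2S,3Z)-3-(iodomethylidene)-6-methylhept-5-en-2-yl] carbonate
Conditions: 6 (excess), Hoveyda–Grubbs II (3 mol%), CH2Cl2, 40 °C, sealed tube
Reagents that add atoms: none
Why: Olefin cross-metathesis with excess 2-methylbut-2-ene converts only the monosubstituted allyl terminus into a prenyl group; the trisubstituted iodoalkene is inert and no stereocentre is touched.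

**Step 3**
Reactants: 8 (2Z)-3-methylpent-2-en-4-yn-1-ol
Product: 9 (2Z)-3-methylpenta-2,4-dien-1-ol
Conditions: H2 (1 atm), Lindlar catalyst, quinoline, EtOAc, 0 °C
Reagents that add atoms: none
Why: Lindlar semihydrogenation stops the terminal conjugated alkyne at the vinyl stage and leaves the Z-trisubstituted alkene unchanged.

**Step 4**
Reactants: 9 (2Z)-3-methylpenta-2,4-dien-1-ol; 7 tert-butyl [(2S,3Z)-3-(iodomethylidene)-6-methylhept-5-en-2-yl] carbonate
Product: 11 tert-butyl [(2S,3Z,7Z)-9-hydroxy-7-methyl-3-(3-methylbut-2-en-1-yl)nona-3,7-dien-2-yl] carbonate, via borane 10 (not isolated)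
Conditions: 9-BBN (2.2 equiv), THF, 0 °C → rt; then aq. Cs2CO3, 7, Pd(dppf)Cl2 (5 mol%), AsPh3, DMF, rt
Reagents that add atoms: none
Why: 9-BBN hydroborates only the terminal vinyl group (anti-Markovnikov) and the B-alkyl Suzuki–Miyaura coupling joins it to the vinyl iodide with retention of Z geometry; at rt, C–I oxidative addition outpaces ionisation of the hindered allylic carbonate.

**Step 5**
Reactants: 11 tert-butyl [(2S,3Z,7Z)-9-hydroxy-7-methyl-3-(3-methylbut-2-en-1-yl)nona-3,7-dien-2-yl] carbonate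
Product: 12 tert-butyl [(2S,3Z,7S,8S)-8-bromo-7-chloro-9-hydroxy-7-methyl-3-(3-methylbut-2-en-1-yl)non-3-en-2-yl] carbonate
Conditions: NBS, ClTi(OiPr)3, chiral tridentate Schiff-base (salicylaldimine amino-alcohol) ligand (20 mol%), hexanes, −20 °C
Reagents that add atoms: N-bromosuccinimide, BrN1C(=O)CCC1=O; chlorotitanium triisopropoxide, CC(C)O[Ti](Cl)(OC(C)C)OC(C)C
Why: Titanium/Schiff-base-catalysed enantioselective bromochlorination of allylic alcohols (Burns bromochlorination) activates only the Ti-bound allylic alcohol alkene; the ligand selects the bromonium face and chloride adds anti at the tertiary carbon, giving (7S,8S) from the Z-olefin while the two remote alkenes are spared.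

**Step 6**
Reactants: 12 tert-butyl [(2S,3Z,7S,8S)-8-bromo-7-chloro-9-hydroxy-7-methyl-3-(3-methylbut-2-en-1-yl)non-3-en-2-yl] carbonate
Product: 16 (4S,5S)-4-[(1S,3S,4S)-3-bromo-4-chloro-4-methylcyclohexyl]-5-methyl-4-(3-methylbut-2-en-1-yl)-1,3-dioxolan-2-one, via triflate 13 (not isolated), via bromiranium triflate 14 (not isolated), via dioxolanylium triflate 15 (not isolated)
Conditions: Tf2O, 2,6-di-tert-butyl-4-methylpyridine, CH2Cl2, −78 °C; then HFIP (CH2Cl2/HFIP 4:1), −40 → 0 °C
Reagents that add atoms: none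
Why: Proposed new method: the primary triflate ionises with anchimeric assistance of the vicinal bromine to a bromiranium ion, which the trisubstituted alkene opens at the unhindered CH2 carbon through a chair transition state in which Br must be equatorial (anti to the forming C–C bond), hence Cl equatorial, CH3 axial and the alkene terminus equatorial, fixing ring C-1 as S; the Boc carbonyl oxygen, held on the opposite alkene face by A(1,3) strain at the (S)-carbinol, adds anti across the Z-alkene (setting the quaternary carbinol as S) and loses isobutene, so the cyclohexane and the 1,3-dioxolan-2-one form together; the closest known reaction types are neighbouring-bromine-assisted sulfonate solvolysis, π-participating sulfonate (cation–olefin) cyclisations, stereospecific bromiranium polyene cyclisations of enantioenriched bromochlorides in HFIP, and tert-butyl-carbonate-terminated cation–olefin and halo-cyclisations.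

**Step 7**
Reactants: 16 (4S,5S)-4-[(1S,3S,4S)-3-bromo-4-chloro-4-methylcyclohexyl]-5-methyl-4-(3-methylbut-2-en-1-yl)-1,3-dioxolan-2-one
Product: 17 (2S,3S)-3-[(1S,3S,4S)-3-bromo-4-chloro-4-methylcyclohexyl]-6-methylhept-5-ene-2,3-diol
Conditions: K2CO3 (cat.), MeOH, rt
Reagents that add atoms: none
Why: Transesterification (methanolysis) of the cyclic carbonate releases the diol; the equatorial halides have no anti-periplanar ring hydrogen for E2 and no stereocentre is touched.

**Step 8**
Reactants: 17 (2S,3S)-3-[(1S,3S,4S)-3-bromo-4-chloro-4-methylcyclohexyl]-6-methylhept-5-ene-2,3-diol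
Product: 18 (3S)-3-[(1S,3S,4S)-3-bromo-4-chloro-4-methylcyclohexyl]-3-hydroxy-6-methylhept-5-en-2-one
Conditions: IBX, DMSO, rt
Reagents that add atoms: none
Why: IBX oxidation of the secondary alcohol of a sec,tert-1,2-diol gives the α-ketol without C–C cleavage; the auxiliary carbinol stereocentre is erased on purpose and the tertiary carbinol is unaffected.

**Step 9**
Reactants: 18 (3S)-3-[(1S,3S,4S)-3-bromo-4-chloro-4-methylcyclohexyl]-3-hydroxy-6-methylhept-5-en-2-one
Product: 19 (3S)-3-[(1S,3S,4S)-3-bromo-4-chloro-4-methylcyclohexyl]-4-[(2R)-3,3-dimethyloxiran-2-yl]-3-hydroxybutan-2-one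
Conditions: D-fructose-derived Shi ketone (30 mol%), Oxone, K2CO3, Bu4NHSO4, MeCN/DMM–aq. borate buffer (pH 10.5), 0 °C
Reagents that add atoms: potassium peroxymonosulfate, [K+].[O-]S(=O)(=O)OO
Why: Shi asymmetric epoxidation (chiral dioxirane, spiro transition state) of the trisubstituted prenyl alkene gives the (R)-2,2-dimethyl-3-alkyl oxirane under reagent control, independent of the remote stereocentres.

**Compound list**
1 | (S)-but-3-yn-2-ol | C[C@H](O)C#C | starting material
2 | allylmagnesium bromide | C=CC[Mg]Br | starting material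
3 | (5S)-5-methyl-4-(prop-2-en-1-yl)-2,5-dihydro-1,2-oxamagnesole (chelated vinylmagnesium alkoxide) | C[C@@H]1O[Mg]C=C1CC=C | intermediate
4 | iodomagnesium (2S,3Z)-3-(iodomethylidene)hex-5-en-2-olate | C[C@H](O[Mg]I)/C(CC=C)=C\I | intermediate
5 | tert-butyl [(2S,3Z)-3-(iodomethylidene)hex-5-en-2-yl] carbonate | C[C@H](OC(=O)OC(C)(C)C)/C(CC=C)=C\I | intermediate
6 | 2-methylbut-2-ene | CC=C(C)C | starting material
7 | tert-butyl [(2S,3Z)-3-(iodomethylidene)-6-methylhept-5-en-2-yl] carbonate | C[C@H](OC(=O)OC(C)(C)C)/C(CC=C(C)C)=C\I | intermediate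
8 | (2Z)-3-methylpent-2-en-4-yn-1-ol | C#C/C(C)=C\CO | starting material
9 | (2Z)-3-methylpenta-2,4-dien-1-ol | C=C/C(C)=C\CO | intermediate
10 | 9-{(3Z)-5-[(9-borabicyclo[3.3.1]nonan-9-yl)oxy]-3-methylpent-3-en-1-yl}-9-borabicyclo[3.3.1]nonane | B1(CC/C(C)=C\COB2C3CCCC2CCC3)C2CCCC1CCC2 | intermediate
11 | tert-butyl [(2S,3Z,7Z)-9-hydroxy-7-methyl-3-(3-methylbut-2-en-1-yl)nona-3,7-dien-2-yl] carbonate | C[C@H](OC(=O)OC(C)(C)C)/C(CC=C(C)C)=C\CC/C(C)=C\CO | intermediate
12 | tert-butyl [(2S,3Z,7S,8S)-8-bromo-7-chloro-9-hydroxy-7-methyl-3-(3-methylbut-2-en-1-yl)non-3-en-2-yl] carbonate | C[C@H](OC(=O)OC(C)(C)C)/C(CC=C(C)C)=C\CC[C@](C)(Cl)[C@@H](Br)CO | intermediate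
13 | (2S,3S,7Z,8S)-2-bromo-8-[(tert-butoxycarbonyl)oxy]-3-chloro-3-methyl-7-(3-methylbut-2-en-1-yl)non-7-en-1-yl trifluoromethanesulfonate | C[C@H](OC(=O)OC(C)(C)C)/C(CC=C(C)C)=C\CC[C@](C)(Cl)[C@@H](Br)COS(=O)(=O)C(F)(F)F | intermediate
14 | bromiranium triflate from 13 (Br bridging the former CHBr and CH2OTf carbons) | C[C@H](OC(=O)OC(C)(C)C)/C(CC=C(C)C)=C\CC[C@](C)(Cl)[C@@H]1C[Br+]1.[O-]S(=O)(=O)C(F)(F)F | intermediate
15 | (4S,5S)-4-[(1S,3S,4S)-3-bromo-4-chloro-4-methylcyclohexyl]-2-tert-butoxy-5-methyl-4-(3-methylbut-2-en-1-yl)-1,3-dioxolan-2-ylium triflate | C[C@@H]1O[C+](OC(C)(C)C)O[C@@]1(CC=C(C)C)[C@H]2CC[C@](C)(Cl)[C@@H](Br)C2.[O-]S(=O)(=O)C(F)(F)F | intermediate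
16 | (4S,5S)-4-[(1S,3S,4S)-3-bromo-4-chloro-4-methylcyclohexyl]-5-methyl-4-(3-methylbut-2-en-1-yl)-1,3-dioxolan-2-one | C[C@@H]1OC(=O)O[C@@]1(CC=C(C)C)[C@H]2CC[C@](C)(Cl)[C@@H](Br)C2 | intermediate
17 | (2S,3S)-3-[(1S,3S,4S)-3-bromo-4-chloro-4-methylcyclohexyl]-6-methylhept-5-ene-2,3-diol | C[C@H](O)[C@](O)(CC=C(C)C)[C@H]1CC[C@](C)(Cl)[C@@H](Br)C1 | intermediate
18 | (3S)-3-[(1S,3S,4S)-3-bromo-4-chloro-4-methylcyclohexyl]-3-hydroxy-6-methylhept-5-en-2-one | CC(=O)[C@](O)(CC=C(C)C)[C@H]1CC[C@](C)(Cl)[C@@H](Br)C1 | intermediate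
19 | (3S)-3-[(1S,3S,4S)-3-bromo-4-chloro-4-methylcyclohexyl]-4-[(2R)-3,3-dimethyloxiran-2-yl]-3-hydroxybutan-2-one | CC(=O)[C@](O)(C[C@H]1OC1(C)C)[C@H]1CC[C@](C)(Cl)[C@@H](Br)C1 | target

**Total step count:** 9. **Longest linear sequence:** 8 (steps 1, 2, 4, 5, 6, 7, 8, 9; step 3 is a one-step side branch).

**Steps most likely to fail, with fallbacks**

Step 6 is the least precedented step. The triflate may be consumed by solvent capture, the cation may end by proton loss instead of carbonate capture, or the tertiary C–Cl bond may ionise in HFIP. The fallback generates the same cation by halide abstraction instead of sulfonate solvolysis, in a non-solvolytic medium. It sets out from 12: Appel iodination (I2, PPh3, imidazole, CH2Cl2, 0 °C) gives tert-butyl [(2S,3Z,7S,8R)-8-bromo-7-chloro-9-iodo-7-methyl-3-(3-methylbut-2-en-1-yl)non-3-en-2-yl] carbonate F1. Silver triflate with 2,6-di-tert-butyl-4-methylpyridine in CH2Cl2 at −40 °C then removes iodide with bromine participation; iodide is far more argentophilic than the tertiary chloride. This gives 14 directly, which closes through 15, and the route is rejoined at 16.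

Step 5 may suffer from competing bromination of the electron-rich prenyl alkene, or from lower selectivity with a Z-trisubstituted substrate carrying three alkenes. The fallback postpones the prenyl group until after halogenation. It sets out from 5: coupling of 5 with borane 10 under the step 4 conditions gives tert-butyl [(2S,3Z,7Z)-9-hydroxy-7-methyl-3-(prop-2-en-1-yl)nona-3,7-dien-2-yl] carbonate F2, whose only other alkenes are a monosubstituted one and the deactivated allylic-carbonate one. The same Ti/Schiff-base bromochlorination gives tert-butyl [(2S,3Z,7S,8S)-8-bromo-7-chloro-9-hydroxy-7-methyl-3-(prop-2-en-1-yl)non-3-en-2-yl] carbonate F3. Cross-metathesis of F3 with 6 (Hoveyda–Grubbs II) rejoins the route at 12.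

Step 4 may fail if Pd(0) ionises the allylic tert-butyl carbonate during the coupling. The fallback installs the carbonate only after the palladium step. It sets out from 1: step 1 is run with an aqueous NH4Cl quench in place of Boc2O (through 3 and 4) to give (2S,3Z)-3-(iodomethylidene)hex-5-en-2-ol F4, and cross-metathesis with 6 gives (2S,3Z)-3-(iodomethylidene)-6-methylhept-5-en-2-ol F5. In parallel 9 is silylated (TBSCl, imidazole) to tert-butyldimethyl{[(2Z)-3-methylpenta-2,4-dien-1-yl]oxy}silane F6 and hydroborated to 9-{(3Z)-5-[(tert-butyldimethylsilyl)oxy]-3-methylpent-3-en-1-yl}-9-borabicyclo[3.3.1]nonane F7. Suzuki coupling of F7 with F5 gives (2S,3Z,7Z)-9-[(tert-butyldimethylsilyl)oxy]-7-methyl-3-(3-methylbut-2-en-1-yl)nona-3,7-dien-2-ol F8. Boc2O/DMAP gives tert-butyl [(2S,3Z,7Z)-9-[(tert-butyldimethylsilyl)oxy]-7-methyl-3-(3-methylbut-2-en-1-yl)nona-3,7-dien-2-yl] carbonate F9, and HF·pyridine removes the silyl ether to rejoin the route at 11.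

**Further compounds**
F1 | step 6 | tert-butyl [(2S,3Z,7S,8R)-8-bromo-7-chloro-9-iodo-7-methyl-3-(3-methylbut-2-en-1-yl)non-3-en-2-yl] carbonate | C[C@H](OC(=O)OC(C)(C)C)/C(CC=C(C)C)=C\CC[C@](C)(Cl)[C@@H](Br)CI
F2 | step 5 | tert-butyl [(2S,3Z,7Z)-9-hydroxy-7-methyl-3-(prop-2-en-1-yl)nona-3,7-dien-2-yl] carbonate | C[C@H](OC(=O)OC(C)(C)C)/C(CC=C)=C\CC/C(C)=C\CO
F3 | step 5 | tert-butyl [(2S,3Z,7S,8S)-8-bromo-7-chloro-9-hydroxy-7-methyl-3-(prop-2-en-1-yl)non-3-en-2-yl] carbonate | C[C@H](OC(=O)OC(C)(C)C)/C(CC=C)=C\CC[C@](C)(Cl)[C@@H](Br)CO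
F4 | step 4 | (2S,3Z)-3-(iodomethylidene)hex-5-en-2-ol | C[C@H](O)/C(CC=C)=C\I
F5 | step 4 | (2S,3Z)-3-(iodomethylidene)-6-methylhept-5-en-2-ol | C[C@H](O)/C(CC=C(C)C)=C\I
F6 | step 4 | tert-butyldimethyl{[(2Z)-3-methylpenta-2,4-dien-1-yl]oxy}silane | C=C/C(C)=C\CO[Si](C)(C)C(C)(C)C
F7 | step 4 | 9-{(3Z)-5-[(tert-butyldimethylsilyl)oxy]-3-methylpent-3-en-1-yl}-9-borabicyclo[3.3.1]nonane | B1(CC/C(C)=C\CO[Si](C)(C)C(C)(C)C)C2CCCC1CCC2
F8 | step 4 | (2S,3Z,7Z)-9-[(tert-butyldimethylsilyl)oxy]-7-methyl-3-(3-methylbut-2-en-1-yl)nona-3,7-dien-2-ol | C[C@H](O)/C(CC=C(C)C)=C\CC/C(C)=C\CO[Si](C)(C)C(C)(C)C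
F9 | step 4 | tert-butyl [(2S,3Z,7Z)-9-[(tert-butyldimethylsilyl)oxy]-7-methyl-3-(3-methylbut-2-en-1-yl)nona-3,7-dien-2-yl] carbonate | C[C@H](OC(=O)OC(C)(C)C)/C(CC=C(C)C)=C\CC/C(C)=C\CO[Si](C)(C)C(C)(C)C
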